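A small charge of initiator, 4.0 mM against 0.40 M of starting material, set the red flask going, and this same flask is the one asked about.

| flask | starting material | coupling partner | initiator | temperature | remark | time |
|---|---|---|---|---|---|---|
| red | 0.40 M | 0.48 M | 4 mM | 20 °C | the very flask that is asked about, followed so far |  |
| green | 0.40 M | 0.24 M | 4 mM | 15 °C | run made earlier |  |
| flask | 0.40 M | 0.480 M | 4.0 mM | 20 °C |  | 30 h |

- red (time / h: product / %, starting material / %): 1.50: 29, 75; 5.00: 52, 49; 8.00: 57, 42; 12.0: 64, 33; 20.0: 68, 30; 25.0: 63, 34; 30.0: 63, 31
- green (time / min: product / %, starting material / %): 8.00: 1, 101; 12.0: 6, 97; 15.0: 4, 96; 25.0: 2, 97; 40.0: 2, 94; 60.0: 8, 95; 90.0: 8, 93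

(scatter of a reading: 2 percentage points)

- north-west: at 30 h take out 90% of the released group then present, then wait 30 h
- north-east: change nothing and wait 30 h more
- west: at 30 h add coupling partner, 50.0% of the amount charged, then wait 30 h
- south-east: at 30 h raise the temperature by 25 K, then wait 30 h

- product, in percent of the starting material first charged, at 30 h
- the option that brings most further product ("none" if no option brings more than 2 percentage points) (north-west / north-east / west / south-east / none)
- product present, in percent of the starting material first charged, after north-east
- product present, in percent of the starting material first charged, after west

- what is added takes up no volume worth counting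
- the numbers in the tables scatter by 2 percentage points (one standard deviation)

The red readings rose fast and then stood: from 12.0 h on, the product averaged 64.5% and the starting material 32.0%, so the balance of starting material, the reagent charged in the smaller amount, summed to 96.5% and showed a stop with much of it unused. But a one-to-one count then promised 0.222 M of coupling partner still free, though the partner was never read, so a stop with both reagents apparently on hand wanted explaining. The green run, ended at 90.0 min with 8% product, was too short to speak of a stall. So I wagered that the partner was being lost by a route of its own, which would make it the limiting reagent although charged in excess, and I carried the partner yield, 0.538, that is product formed per coupling partner charged.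

On that wager, waiting, taking out released group and heating add no partner, so I expected the flask to stay near 64.5%. West adds 0.240 M of partner, worth 32 percentage points at the same yield, about equal to the unused starting material, so I reckoned 96.8% and chose west.

The forecast, saying “I favour reversible exchange with the released group”, gave 65% now, 65.5% after waiting, 74% after west, and north-west as best, so it parted from my reckoning on the choice.

The flask gave 66.1% at 30 h, 66.2% after north-east, 99.1% after west, and west as best, with a gain of 33 points.

    initiator → 2 initiating radical (k = 2.50 × 10⁻⁴ /min, Ea = 101 kJ/mol)
    starting material + initiating radical → capped initiator + first chain carrier (k = 1.40 × 10⁵ /M/s, Ea = 15.0 kJ/mol)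
    coupling partner + first chain carrier → product + second chain carrier (k = 69000 /M/min, Ea = 44.0 kJ/mol)
    starting material + second chain carrier → released group + first chain carrier (k = 1.40 × 10⁵ /M/min, Ea = 42.0 kJ/mol)
    2 first chain carrier → ended chains (k = 6.00 × 10⁶ /M/s, Ea = 19.0 kJ/mol)
    2 coupling partner → homo dimer (k = 0.00740 /M/min, Ea = 63.0 kJ/mol)
    (constants at 20 °C)

At 30.0 h the flask held 0.0943% of its coupling partner free and 0.108 M of homo dimer, each holding two partners, so product and homo dimer together account for 0.480 M of partner, and the yield stood at 0.550. In the run without the homo dimer step, west brought 0 points of further product, against 33 points with that step. For the neighbour charged with 0.12 M of partner, my yield gives 16.1% product, but that flask gave 24.3%, a yield higher than mine, 0.810, with 0.0113 M of homo dimer.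

The numbers in the tables are calculated with made-up constants, and the scatter is random.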